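**Retrosynthetic overview**
1. Pyran ring C is formed last. The 2,2-dimethyl-2H-chromene is cut at C3–C4 and at O1–C2, back to formyl benzil 7 and (2-methylprop-1-enyl)boronic acid 8; one condensation/electrocyclisation cascade, run without protecting groups.
2. Enabling feature: O1 and C4 of the pyran ring sit on neighbouring carbons of benzene ring A (C8a and C4a), the retron of an ortho-hydroxybenzaldehyde. C2 is a gem-dimethyl carbon, and the other hydroxyl ortho to C4a (5-OH) is held by a six-membered hydrogen bond to the C6 aryl ketone, so only O1 is free to close the ring.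
3. The 1,2-diketone is cut at the ring A–C(=O) bond: ortho-hydroxyalkylation of ring A with 4-hydroxyphenylglyoxal 5 (which brings ring B), then benzoin-to-benzil oxidation.
4. The prenyl group comes from C-alkylation of mirror-symmetric 2,6-dihydroxy-4-methoxybenzaldehyde 2. Its two free ring carbons are equivalent, so prenylation and the later glyoxal addition are regiochemically unambiguous. 2 comes from 2,4,6-trihydroxybenzaldehyde 1 by para-selective O-methylation.
5. Ring order: rings A and B are bought, ring C is closed in the final step.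

Key step: step 5

Remark: the target has no stereocentre and is treated as the open, hydrogen-bonded 2-hydroxybenzil drawn; 5 is used as its commercial hydrate.

**Step 1**
Reactants: 1 2,4,6-trihydroxybenzaldehyde
Product: 2 2,6-dihydroxy-4-methoxybenzaldehyde
Conditions: Me2SO4 (1.0 equiv), K2CO3 (1.0 equiv), acetone, 0 °C to rt
Reagents that add atoms: dimethyl sulfate, COS(=O)(=O)OC
Why: Williamson ether synthesis with one equivalent of base, in which the 4-hydroxyl (para to the formyl group, the most acidic and the only one not hydrogen-bonded to the C=O) should be methylated first, leaving the mirror-symmetric 2,6-diol.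

**Step 2**
Reactants: 2 2,6-dihydroxy-4-methoxybenzaldehyde; 3 1-bromo-3-methylbut-2-ene (prenyl bromide)
Product: 4 2,6-dihydroxy-4-methoxy-3-(3-methylbut-2-en-1-yl)benzaldehyde
Conditions: 3 (1.0 equiv), KOH (10% in H2O), 0 °C to rt
Reagents that add atoms: none
Why: C-alkylation of an ambident phenoxide (C-prenylation of a phloroglucinol-type ring) in water, where solvation of oxygen favours attack through carbon; the two unsubstituted ring carbons of 2 are equivalent by symmetry, so mono-alkylation can give only one regioisomer.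

**Step 3**
Reactants: 4 2,6-dihydroxy-4-methoxy-3-(3-methylbut-2-en-1-yl)benzaldehyde; 5 4-hydroxyphenylglyoxal hydrate
Product: 6 rac-2,6-dihydroxy-3-[1-hydroxy-2-(4-hydroxyphenyl)-2-oxoethyl]-4-methoxy-5-(3-methylbut-2-en-1-yl)benzaldehyde
Conditions: 5 (1.5 equiv), MgCl2 (1.5 equiv), Et3N (3 equiv), THF, 0 °C to rt; then cold 1 M HCl
Reagents that add atoms: none
Why: Lederer–Manasse-type ortho-hydroxyalkylation of a magnesium phenoxide (Friedel–Crafts hydroxyalkylation), in which the only unsubstituted ring carbon adds to the strongly electrophilic glyoxal aldehyde carbon inside a magnesium chelate while the ring formyl group, deactivated by two flanking phenoxides, stays untouched; the new carbinol centre forms as a racemate and is erased in step 4.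

**Step 4**
Reactants: 6 rac-2,6-dihydroxy-3-[1-hydroxy-2-(4-hydroxyphenyl)-2-oxoethyl]-4-methoxy-5-(3-methylbut-2-en-1-yl)benzaldehyde
Product: 7 2,6-dihydroxy-3-[2-(4-hydroxyphenyl)-2-oxoacetyl]-4-methoxy-5-(3-methylbut-2-en-1-yl)benzaldehyde
Conditions: MnO2 (activated, 10 equiv), EtOAc, rt
Reagents that add atoms: none
Why: Benzoin-to-benzil oxidation of a benzylic α-hydroxy ketone with MnO2, a neutral heterogeneous oxidant that should leave the prenyl olefin, the formyl group and the acyl-deactivated phenols untouched.

**Step 5**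
Reactants: 7 2,6-dihydroxy-3-[2-(4-hydroxyphenyl)-2-oxoacetyl]-4-methoxy-5-(3-methylbut-2-en-1-yl)benzaldehyde; 8 (2-methylprop-1-en-1-yl)boronic acid
Product: 11 1-[5-hydroxy-7-methoxy-2,2-dimethyl-8-(3-methylbut-2-en-1-yl)-2H-chromen-6-yl]-2-(4-hydroxyphenyl)ethane-1,2-dione (target CNP0184805.0), via allylic amine adduct 9 (not isolated), via vinylogous ortho-quinone methide 10 (not isolated)
Conditions: 8 (2.0 equiv), Bn2NH (0.4 equiv), 1,4-dioxane, 90 °C
Reagents that add atoms: none
Why: Dibenzylamine condenses with the formyl group of 7 to an iminium ion stabilised by the ortho phenoxide, boronic acid 8 binds to that phenoxide as a tetracoordinate boronate and passes its alkenyl group to the iminium carbon within the chelate (Petasis borono-Mannich step, new C4–C3 bond) to give allylic amine 9, which expels the amine again and leaves the vinylogous ortho-quinone methide 10. Pyran ring C then closes by a thermal disrotatory oxa-6π-electrocyclisation of the 1-oxatriene O=C8a–C4a=C4–C3=C2 (new O1–C2 bond), which restores the aromaticity of ring A and places the double bond at C3=C4. The closest known reaction type is the secondary-amine-catalysed condensation of salicylaldehydes with alkenylboronic acids to 2H-chromenes, used here with a 2,2-disubstituted alkenyl group. No stereocentre remains: C2 carries two methyl groups and the carbinamine centre of racemic 9 is planarised in 10. The selectivity needed is between the two hydroxyls ortho to the formyl carbon: the C–C bond formation is identical from either, the two quinone methide tautomers interconvert by proton shift, and closure should go to the oxygen next to the prenyl group because the other hydroxyl stays locked in a six-membered hydrogen bond to the aryl ketone C=O, the same bias that makes 2,4-dihydroxyaryl ketones close chromene rings onto their non-chelated oxygen. Chemoselectivity for the aldehyde over the 1,2-diketone rests on the need for a phenoxide-flanked iminium ion, which a secondary amine cannot form at the hindered diaryl ketone carbons.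

**Compound list**
1 | 2,4,6-trihydroxybenzaldehyde | O=Cc1c(O)cc(O)cc1O | starting material
2 | 2,6-dihydroxy-4-methoxybenzaldehyde | COc1cc(O)c(C=O)c(O)c1 | intermediate
3 | 1-bromo-3-methylbut-2-ene (prenyl bromide) | CC(C)=CCBr | starting material
4 | 2,6-dihydroxy-4-methoxy-3-(3-methylbut-2-en-1-yl)benzaldehyde | COc1cc(O)c(C=O)c(O)c1CC=C(C)C | intermediate
5 | 4-hydroxyphenylglyoxal hydrate (2,2-dihydroxy-1-(4-hydroxyphenyl)ethan-1-one) | O=C(C(O)O)c1ccc(O)cc1 | starting material
6 | rac-2,6-dihydroxy-3-[1-hydroxy-2-(4-hydroxyphenyl)-2-oxoethyl]-4-methoxy-5-(3-methylbut-2-en-1-yl)benzaldehyde (racemic at the carbinol carbon) | COc1c(CC=C(C)C)c(O)c(C=O)c(O)c1C(O)C(=O)c1ccc(O)cc1 | intermediate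
7 | 2,6-dihydroxy-3-[2-(4-hydroxyphenyl)-2-oxoacetyl]-4-methoxy-5-(3-methylbut-2-en-1-yl)benzaldehyde | COc1c(CC=C(C)C)c(O)c(C=O)c(O)c1C(=O)C(=O)c1ccc(O)cc1 | intermediate
8 | (2-methylprop-1-en-1-yl)boronic acid | CC(C)=CB(O)O | starting material
9 | rac-1-{3-[1-(dibenzylamino)-3-methylbut-2-en-1-yl]-2,4-dihydroxy-6-methoxy-5-(3-methylbut-2-en-1-yl)phenyl}-2-(4-hydroxyphenyl)ethane-1,2-dione (allylic amine adduct, racemic at the carbinamine carbon) | COc1c(CC=C(C)C)c(O)c(C(C=C(C)C)N(Cc2ccccc2)Cc2ccccc2)c(O)c1C(=O)C(=O)c1ccc(O)cc1 | intermediate (not isolated)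
10 | vinylogous ortho-quinone methide: cyclohexa-2,4-dienone of ring A carrying a 3-methylbut-2-enylidene group on the carbon next to the ring C=O, the chain lying on the side of that C=O | O=C1C(CC=C(C)C)=C(OC)C(C(=O)C(=O)c2ccc(O)cc2)=C(O)/C1=C/C=C(C)C | intermediate (not isolated)
11 | 1-[5-hydroxy-7-methoxy-2,2-dimethyl-8-(3-methylbut-2-en-1-yl)-2H-chromen-6-yl]-2-(4-hydroxyphenyl)ethane-1,2-dione | COc1c(CC=C(C)C)c2c(c(O)c1C(=O)C(=O)c1ccc(O)cc1)C=CC(C)(C)O2 | target

**Step count and risks**
Total step count: 5. Longest linear sequence: 5 steps (1 → 2 → 4 → 6 → 7 → 11).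

Steps most likely to fail:

Step 3. The first adduct may lose water to an ortho-quinone methide that captures a second molecule of 4 (double arylation of the glyoxal carbon). Alternatively, the formyl-deactivated ring may add so slowly that the glyoxal is lost by disproportionation. The fallback brings the carbon in at the ketone oxidation level by Friedel–Crafts acylation before the acid-sensitive prenyl group is present; it sets out from 2 and comes back at 7. Commercial 4-hydroxyphenylglyoxylic acid is pivaloylated (PivCl, pyridine) to 2-oxo-2-[4-(pivaloyloxy)phenyl]acetic acid F1. This is converted with (COCl)2 and catalytic DMF into 2-oxo-2-[4-(pivaloyloxy)phenyl]acetyl chloride F2. Acylation of 2 with F2 (TiCl4, CH2Cl2, 0 °C to rt) at one of its two equivalent ring carbons should give 4-[2-(3-formyl-2,4-dihydroxy-6-methoxyphenyl)-2-oxoacetyl]phenyl pivalate F3. C-prenylation of F3 with 3 (DBU, THF) at the only remaining ring carbon should give 4-{2-[3-formyl-2,4-dihydroxy-6-methoxy-5-(3-methylbut-2-en-1-yl)phenyl]-2-oxoacetyl}phenyl pivalate F4. K2CO3 in MeOH at rt then cleaves the aryl pivalate to give 7.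

Step 5. The ring may close onto the wrong hydroxyl if the hydrogen bond to the ketone does not dominate. Iminium formation at the doubly hydrogen-bonded aldehyde may be slow, or the amine and boronic acid may be tied up by the 1,2-diketone. The fallback is a stoichiometric organomagnesium addition with dehydrative ring closure, run before the diketone exists and with the competing hydroxyl blocked; it sets out from 4 and comes back at 11. Mono-O-allylation of 4 (allyl bromide 1.0 equiv, K2CO3, acetone) at the less hindered hydroxyl, the one next to the ring C–H, should give 6-(allyloxy)-2-hydroxy-4-methoxy-3-(3-methylbut-2-en-1-yl)benzaldehyde F5. Me2C=CHMgBr (2.2 equiv, THF, 0 °C) should add to the formyl group to give rac-3-(allyloxy)-2-(1-hydroxy-3-methylbut-2-en-1-yl)-5-methoxy-6-(3-methylbut-2-en-1-yl)phenol F6. Catalytic PPTS in toluene at 60 °C ionises this to the ortho-quinone methide, which can close only onto the free oxygen, giving 5-(allyloxy)-7-methoxy-2,2-dimethyl-8-(3-methylbut-2-en-1-yl)-2H-chromene F7. Pd(PPh3)4 with morpholine removes the allyl group to give 7-methoxy-2,2-dimethyl-8-(3-methylbut-2-en-1-yl)-2H-chromen-5-ol F8. Hydroxyalkylation with 5 under the conditions of step 3 at the only free ring carbon should give rac-2-hydroxy-2-[5-hydroxy-7-methoxy-2,2-dimethyl-8-(3-methylbut-2-en-1-yl)-2H-chromen-6-yl]-1-(4-hydroxyphenyl)ethan-1-one F9, and MnO2 as in step 4 should give 11.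

Step 2. O-alkylation may compete with C-alkylation, and the ambident phenoxide may be alkylated twice. The fallback is an aromatic Claisen rearrangement; it sets out from 2 and comes back at 4. Mono-O-alkylation of 2 with 3-chloro-3-methylbut-1-yne (K2CO3, KI, catalytic CuI, acetone) should give 2-hydroxy-4-methoxy-6-[(2-methylbut-3-yn-2-yl)oxy]benzaldehyde F10. Semi-hydrogenation (H2, Pd/CaCO3 poisoned with Pb(OAc)2, quinoline, EtOAc) should give 2-hydroxy-4-methoxy-6-[(2-methylbut-3-en-2-yl)oxy]benzaldehyde F11. Heating F11 (PhNEt2, 120 °C) should trigger the [3,3]-sigmatropic shift to the only free ortho carbon, since the other ortho carbon carries the formyl group; allyl inversion delivers the linear prenyl group of 4.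

**Further compounds**
F1 | step 3 | 2-oxo-2-[4-(pivaloyloxy)phenyl]acetic acid | CC(C)(C)C(=O)Oc1ccc(cc1)C(=O)C(=O)O
F2 | step 3 | 2-oxo-2-[4-(pivaloyloxy)phenyl]acetyl chloride | CC(C)(C)C(=O)Oc1ccc(cc1)C(=O)C(=O)Cl
F3 | step 3 | 4-[2-(3-formyl-2,4-dihydroxy-6-methoxyphenyl)-2-oxoacetyl]phenyl pivalate | COc1cc(O)c(C=O)c(O)c1C(=O)C(=O)c1ccc(OC(=O)C(C)(C)C)cc1
F4 | step 3 | 4-{2-[3-formyl-2,4-dihydroxy-6-methoxy-5-(3-methylbut-2-en-1-yl)phenyl]-2-oxoacetyl}phenyl pivalate | COc1c(CC=C(C)C)c(O)c(C=O)c(O)c1C(=O)C(=O)c1ccc(OC(=O)C(C)(C)C)cc1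
F5 | step 5 | 6-(allyloxy)-2-hydroxy-4-methoxy-3-(3-methylbut-2-en-1-yl)benzaldehyde | COc1cc(OCC=C)c(C=O)c(O)c1CC=C(C)C
F6 | step 5 | rac-3-(allyloxy)-2-(1-hydroxy-3-methylbut-2-en-1-yl)-5-methoxy-6-(3-methylbut-2-en-1-yl)phenol | COc1cc(OCC=C)c(C(O)C=C(C)C)c(O)c1CC=C(C)C
F7 | step 5 | 5-(allyloxy)-7-methoxy-2,2-dimethyl-8-(3-methylbut-2-en-1-yl)-2H-chromene | COc1cc(OCC=C)c2c(c1CC=C(C)C)OC(C)(C)C=C2
F8 | step 5 | 7-methoxy-2,2-dimethyl-8-(3-methylbut-2-en-1-yl)-2H-chromen-5-ol | COc1cc(O)c2c(c1CC=C(C)C)OC(C)(C)C=C2
F9 | step 5 | rac-2-hydroxy-2-[5-hydroxy-7-methoxy-2,2-dimethyl-8-(3-methylbut-2-en-1-yl)-2H-chromen-6-yl]-1-(4-hydroxyphenyl)ethan-1-one | COc1c(CC=C(C)C)c2c(c(O)c1C(O)C(=O)c1ccc(O)cc1)C=CC(C)(C)O2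
F10 | step 2 | 2-hydroxy-4-methoxy-6-[(2-methylbut-3-yn-2-yl)oxy]benzaldehyde | COc1cc(O)c(C=O)c(OC(C)(C)C#C)c1
F11 | step 2 | 2-hydroxy-4-methoxy-6-[(2-methylbut-3-en-2-yl)oxy]benzaldehyde | COc1cc(O)c(C=O)c(OC(C)(C)C=C)c1
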